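The meeting on east, south-west and south began at late times: these three flasks share one charge and differ in the time of reading, so the first question was what could stop them before the substrate is gone.

common to all: substrate 0.20 M
- Thursday's: partner 0.20 M; free catalyst 10 mM; run made earlier
- Saturday's: partner 0.31 M; free catalyst 10 mM; run made earlier
- Friday's: partner 0.14 M; free catalyst 5 mM; run made earlier
- east: partner 0.140 M; free catalyst 10 mM; time 2.5 min
- south-west: partner 0.140 M; free catalyst 10 mM; time 4.0 min
- south: partner 0.140 M; free catalyst 10 mM; time 6.0 min

| run | time / min | side product / % | substrate / % | catalyst intermediate C / % | target / % |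
|---|---|---|---|---|---|
| Thursday's | 0.200 | 2.3 | 95.3 | 2.2 | 4.5 |
| Thursday's | 0.667 | 14.2 | 80.6 | 0 | 5.5 |
| Thursday's | 1.00 | 23.8 | 68.4 | 0 | 6.2 |
| Thursday's | 1.50 | 37.8 | 53.8 | 0 | 8.6 |
| Thursday's | 2.50 | 58.9 | 33.8 | 0 | 7.1 |
| Thursday's | 3.00 | 66.0 | 28.9 | 0 | 6.6 |
| Saturday's | 0.250 | 2.5 | 94.3 | 1.3 | 3.6 |
| Saturday's | 0.417 | 7.7 | 87.1 | 0 | 4.1 |
| Saturday's | 0.667 | 15.5 | 79.4 | 0 | 6.1 |
| Saturday's | 1.00 | 26.7 | 68.4 | 0.6 | 5.3 |
| Saturday's | 2.00 | 50.8 | 44.1 | 0 | 6.6 |
| Saturday's | 3.00 | 68.2 | 28.3 | 0.6 | 6.7 |
| Friday's | 0.250 | 0.4 | 97.5 | 0.7 | 0 |
| Friday's | 0.833 | 10.2 | 88.6 | 0.3 | 2.3 |
| Friday's | 1.33 | 19.1 | 77.4 | 1.0 | 0.4 |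
| Friday's | 2.00 | 30.2 | 67.2 | 0 | 1.8 |
| Friday's | 3.00 | 42.9 | 53.8 | 0 | 2.2 |

(standard deviation of a reading: 1 percentage point)

- which of these there is most of at the end, counted by the substrate in it, east (catalyst intermediate C / side product / substrate / target)
- which of these there is most of at the end, counted by the substrate in it, south-west (catalyst intermediate C / side product / substrate / target)
- which of these there is most of at the end, counted by the substrate in it, south (catalyst intermediate C / side product / substrate / target)
- final amount of the leader among these, as a percentage of the substrate charged, in east
- final amount of the leader among these, as a percentage of the substrate charged, in south-west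
- final amount of the leader among these, as a percentage of the substrate charged, in south

- percent here means substrate units held: one side product counts as two
- what was read earlier has a scatter of 1 percentage point, one standard deviation

The bench chemist reported that at 3.00 min Thursday's substrate read 28.9% and Saturday's 28.3%, although their partner charges were 0.20 M and 0.31 M, so the partner charge did not show in these readings. Friday's run, with 5 mM of free catalyst and 0.14 M of partner, still read 53.8% at that time, more than Thursday's.

The second speaker objected that a level is not an amount. Of the two reagents, partner is the smaller charge, 0.700 of the substrate charge, and so the limiting reagent on paper. She offered her own balance as a supposition: one partner pays for one turnover, a turnover gives one target, and a side product holds two substrate units, so one partner carries two units. She put the figure at 1.40, the partner reach: the substrate charges that the partner charge can carry into side product. It stands above one, so on her supposition substrate goes before partner. Her rule for partner used, as a share of its charge, was side product, plus two times target, plus two times the catalyst not free, each in fractions of the substrate charge, divided by the reach.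

The forecast named side product as leader in east, side product in south-west and side product in south, at 58.5%, 75% and 85%, on the ground that “Everything else becomes side product”.

The flasks give side product at 58.1% in east, side product at 76.3% in south-west and side product at 87.3% in south, so the forecast stands within its margins.

    partner + free catalyst → catalyst intermediate A (k = 5.00 M⁻¹ s⁻¹)
    substrate + catalyst intermediate A ⇌ catalyst intermediate B (K = 1.10 M⁻¹, k = 0.590 M⁻¹ s⁻¹)
    catalyst intermediate B → released group + catalyst intermediate C (k = 1.90 s⁻¹)
    catalyst intermediate C → free catalyst + target (k = 0.600 s⁻¹)
    substrate + target → side product (k = 0.340 M⁻¹ s⁻¹)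

South's side product lies 29 percentage points above east's because of its longer time: south read at east's time gives 58.1% against 87.3%. The falling partner is not the brake: east with partner held level gives 59.1% against 58.1%. By the reach, south-west's 76.3% side product, 5.94% target and catalyst not free reckon to 30.4% of partner left; south-west holds 30.4% of its partner beside 18% of its substrate.

A neighbour flask, south-west's recipe with 0.050 M of substrate, has a reach of 5.60, and its 59.6% side product, 22.8% target and catalyst not free reckon to 74.1% of partner left. The computed flask holds 74% of its partner.

The data are simulated on assumed constants.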